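**Plan**

1. Retrosynthetic cuts, in order: the C8–O ester bond; C3–C4, which opens the nine-membered oxonene ring (C1–C2=C3–C4–O–C7–C8–C9–C10) and leaves a butenolide; C7–C8 (vinylogous aldol, releasing 5-methyl-2-silyloxyfuran); C2=C3 (Wittig); the C1 and C10 arms come from cleavage of the cyclobutanone of a ketene [2+2] adduct of (R)-α-phellandrene.
2. Enabling feature: the dihydrofuranol ring (C4, C5=C6, C7, bridging O) with its hemiketal carbon C4 is the lactol of a 5,5-disubstituted butenolide that has gained one carbon substituent at the carbonyl. An alkenyllithium at C3 adding to that carbonyl therefore forms C3–C4, the C4 hemiketal and the oxonene ring in one event.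
3. Forward order: cyclohexene ring (from phellandrene) → butenolide ring attached through C7–C8 → nine-membered oxonene ring closed last → urocanate ester and global deprotection.
4. Stereochemistry: C14 from (R)-α-phellandrene; C1 and C10 from the suprafacial [2+2] anti to the isopropyl group; C7 and C8 together from a catalyst-controlled syn vinylogous Mukaiyama aldol; C4 dictated by C7 through the bridge; the Z C2=C3 olefin from the Wittig step, retained through the alkenyllithium.

Key step: step 13

Remark: positions are numbered as in the eunicellane skeleton. C1 and C10 are the ring-fusion carbons (C1 bears C2, C10 bears C9), C2=C3, C4 is the hemiketal carbon, C5=C6, C7 bears the methyl group and the bridging oxygen, C8 bears the ester, C11(Me)=C12, C14 bears the isopropyl group, C15 is the hydroxymethyl carbon on C3. (R)-(−)-α-Phellandrene is taken as enantiopure. Ethyl iodo(triphenylphosphoranylidene)acetate is used as a preformed reagent, made beforehand from the commercial parent ylide and N-iodosuccinimide.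

**Route**

Step 1
Reactants: 1 (R)-(−)-α-phellandrene
Product: 2 cis-fused 8,8-dichloro-2-methyl-5-(propan-2-yl)bicyclo[4.2.0]oct-2-en-7-one, four-membered ring anti to the isopropyl group
Conditions: Cl3CCOCl, Zn dust, Et2O, ultrasound, 15–20 °C
Reagents that add atoms: trichloroacetyl chloride, ClC(Cl)(Cl)C(Cl)=O (reacts as dichloroketene)
Why: Ketene–diene [2+2] cycloaddition in which dichloroketene adds suprafacially to the disubstituted olefin on the face opposite the isopropyl group, its carbonyl carbon bonding to the diene terminus C1, which sets C1 and C10 cis to each other and anti to C14.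

Step 2
Reactants: 2 dichlorocyclobutanone
Product: 3 2-methyl-5-(propan-2-yl)bicyclo[4.2.0]oct-2-en-7-one, same configuration
Conditions: Zn dust, AcOH, 70 °C
Reagents that add atoms: none
Why: Reductive dechlorination of an α,α-dichloroketone by zinc in acetic acid, which leaves the strained ketone and both ring-fusion centres untouched.

Step 3
Reactants: 3 cyclobutanone
Product: 4 (E)-8-[(dimethylamino)methylidene]-2-methyl-5-(propan-2-yl)bicyclo[4.2.0]oct-2-en-7-one
Conditions: t-BuOCH(NMe2)2 (neat), 60 °C
Reagents that add atoms: tert-butoxybis(dimethylamino)methane (Bredereck's reagent), CN(C)C(OC(C)(C)C)N(C)C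
Why: Aminomethylenation of the only methylene α to the ketone (C9) with Bredereck's reagent gives the vinylogous amide and brings in the future C8.

Step 4
Reactants: 4 enaminone
Product: 5 methyl 2-(2,2-dimethoxyethyl)-3-methyl-6-(propan-2-yl)cyclohex-3-ene-1-carboxylate, ester and acetal arms cis, both trans to the isopropyl group
Conditions: TsOH·H2O, MeOH, reflux
Reagents that add atoms: methanol, CO
Why: Acid-promoted methanolysis of the strained vinylogous amide (retro-Claisen ring opening) cleaves C2–C9 to a methyl ester on C1 and an iminium on the C10 arm that is trapped as the dimethyl acetal, and the cis relationship is kept because no bond to C1 or C10 is broken.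

Step 5
Reactants: 5 ester acetal
Product: 6 2-(2,2-dimethoxyethyl)-3-methyl-6-(propan-2-yl)cyclohex-3-ene-1-carbaldehyde, same configuration
Conditions: i-Bu2AlH (1.1 equiv), CH2Cl2, −78 °C
Reagents that add atoms: none
Why: Partial reduction of the methyl ester at −78 °C should stop at the aluminium hemiacetal, which releases the aldehyde on work-up, and the acetal is inert to the hydride.

Step 6
Reactants: 6 aldehyde
Product: 7 ethyl (Z)-3-[2-(2,2-dimethoxyethyl)-3-methyl-6-(propan-2-yl)cyclohex-3-en-1-yl]-2-iodoprop-2-enoate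
Conditions: Ph3P=C(I)CO2Et, CH2Cl2, 0 °C → rt, dark
Reagents that add atoms: ethyl iodo(triphenyl-λ5-phosphanylidene)acetate, CCOC(=O)C(I)=P(c1ccccc1)(c1ccccc1)c1ccccc1
Why: Wittig olefination with the ester-stabilised α-iodo ylide places C1 trans to the ester and hence cis to iodine, the geometry needed for the Z C2=C3 olefin, under neutral conditions that spare the epimerisable C1 centre.

Step 7
Reactants: 7 iodoenoate
Product: 8 (Z)-3-[2-(2,2-dimethoxyethyl)-3-methyl-6-(propan-2-yl)cyclohex-3-en-1-yl]-2-iodoprop-2-en-1-ol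
Conditions: i-Bu2AlH (2.5 equiv), CH2Cl2, −78 °C
Reagents that add atoms: none
Why: 1,2-Reduction of the enoate to the allylic alcohol, a reaction that does not touch the alkenyl iodide or the acetal.

Step 8
Reactants: 8 iodoallylic alcohol
Product: 9 triisopropylsilyl ether of 8
Conditions: TIPSCl, imidazole, DMF, rt
Reagents that add atoms: chlorotri(propan-2-yl)silane, CC(C)[Si](Cl)(C(C)C)C(C)C
Why: Silylation of the primary allylic alcohol, the bulky triisopropylsilyl group being chosen because it resists oxygen-to-carbon silyl migration in the later 2-lithioallyl ether and survives the mild acid steps.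

Step 9
Reactants: 9 acetal
Product: 10 2-[6-{(Z)-2-iodo-3-[tri(propan-2-yl)silyloxy]prop-1-en-1-yl}-2-methyl-5-(propan-2-yl)cyclohex-2-en-1-yl]acetaldehyde
Conditions: TsOH·H2O (cat.), acetone/H2O (10:1), rt
Reagents that add atoms: water, O
Why: Acid-catalysed hydrolysis of the dimethyl acetal frees the C8 aldehyde, while the primary TIPS ether and the alkenyl iodide are stable to dilute acid.

Step 10
Reactants: 11 α-angelica lactone
Product: 12 trimethyl[(5-methylfuran-2-yl)oxy]silane
Conditions: TMSOTf, Et3N, Et2O, 0 °C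
Reagents that add atoms: trimethylsilyl trifluoromethanesulfonate, C[Si](C)(C)OS(=O)(=O)C(F)(F)F
Why: Soft enolisation of the β,γ-unsaturated lactone with a silyl triflate and an amine base gives the aromatic 2-silyloxyfuran, the standard preparation of such dienoxysilanes.

Step 11
Reactants: 10 aldehyde, 12 silyloxyfuran
Product: 14 (5S)-5-[(1S)-1-hydroxy-2-(cyclohexenyl)ethyl]-5-methylfuran-2(5H)-one (cyclohexenyl unit as in 10), via trimethylsilyl ether 13 (not isolated)
Conditions: Ti(OiPr)4 (20 mol %), (R)-BINOL (20 mol %), 4 Å sieves, Et2O, −20 °C; then 1 M HCl, THF, 0 °C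
Reagents that add atoms: none
Why: Catalytic enantioselective vinylogous Mukaiyama aldol reaction in which the silyloxyfuran attacks through its methyl-bearing carbon (future C7) in the threo (syn, like) sense normally favoured in Lewis-acid additions of 2-silyloxyfurans, while the BINOL–titanium Lewis acid, not the remote C10 centre, is expected to expose the Re face of the aldehyde, so C7 and C8 arise together as (S,S).

Step 12
Reactants: 14 butenolide alcohol
Product: 15 O8-triethylsilyl ether of 14
Conditions: TESOTf, 2,6-lutidine, CH2Cl2, −78 → 0 °C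
Reagents that add atoms: triethylsilyl trifluoromethanesulfonate, CC[Si](CC)(CC)OS(=O)(=O)C(F)(F)F
Why: Silylation of the hindered secondary C8 alcohol with the silyl triflate removes the only acidic hydrogen before the organolithium step, under conditions too weakly basic to cause translactonisation.

Step 13
Reactants: 15 iodoalkenyl butenolide
Product: 18 bridged hemiketal (1S,4R,7S,8S,10R,14R)-4-hydroxy-4,7-epoxy-8-(triethylsilyloxy)-15-(triisopropylsilyloxy)eunicella-2Z,5Z,11-triene, via alkenyllithium 16 (not isolated), via lithium hemiketal alkoxide 17 (not isolated)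
Conditions: t-BuLi (2.1 equiv), THF/Et2O (0.002 M), −100 → −78 °C; then AcOH, −78 °C
Reagents that add atoms: none
Why: Iodine–lithium exchange at −100 °C should convert the alkenyl iodide into the configurationally stable (Z)-alkenyllithium 16, whose C3 carbanion adds 1,2 to the butenolide carbonyl C4 to give the lithium salt 17 of the bridged hemiketal, which is protonated on quench. The closest known reaction types are the halogen–lithium exchange-initiated (Parham-type) anionic cyclisation onto an ester carbonyl and the addition of alkenyllithiums to lactones that stops at the lactol. The nine-membered oxonene ring (C1, C2, C3, C4, O, C7, C8, C9, C10) is the only ring closed, by 9-exo-trig attack on the exocyclic C=O, and the butenolide ring becomes the dihydrofuranol ring. The new stereocentre C4 is fixed by C7, because C3 can reach the carbonyl only from the furanone face that carries the C8 tether and any ring–chain equilibration of the hemiketal returns the same bridged isomer, and the C2=C3 geometry is carried over from the iodide. The step needs exchange to outrun attack of t-BuLi on the lactone (iodide, −100 °C), 1,2- rather than 1,4-addition (hard alkenyllithium, β-carbon C6 flanked by quaternary C7), and ring closure to beat oligomerisation and silyl migration (high dilution, the Z olefin and the cis ring fusion turn both arms toward each other, bulky silyl group on O15). Enolisation cannot compete because the butenolide has no acidic hydrogen (quaternary C7, sp2 C5).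

Step 14
Reactants: 18 bridged hemiketal
Product: 19 (1S,4R,7S,8S,10R,14R)-4-methoxy-4,7-epoxy-15-(triisopropylsilyloxy)eunicella-2Z,5Z,11-trien-8-ol
Conditions: PPTS (cat.), MeOH, rt
Reagents that add atoms: methanol, CO
Why: Acid-catalysed exchange in methanol converts the hemiketal into the methyl ketal through the bridgehead oxocarbenium ion and also cleaves the secondary triethylsilyl ether, while the primary TIPS ether survives, so only the C8 hydroxyl is left free.

Step 15
Reactants: 20 1-methyl-1H-imidazole-4-carbaldehyde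
Product: 21 (E)-3-(1-methyl-1H-imidazol-4-yl)prop-2-enoic acid
Conditions: CH2(CO2H)2, pyridine, piperidine (cat.), 100 °C
Reagents that add atoms: malonic acid, OC(=O)CC(=O)O
Why: Knoevenagel–Doebner condensation with decarboxylation gives the (E)-acrylic acid under thermodynamic control.

Step 16
Reactants: 19 ketal alcohol, 21 N-methylurocanic acid
Product: 22 8-O-[(E)-3-(1-methyl-1H-imidazol-4-yl)prop-2-enoyl] ester of 19
Conditions: DCC, DMAP (cat.), CH2Cl2/DMF, rt
Reagents that add atoms: none
Why: Steglich esterification of the single free hydroxyl, with retention at C8 because its C–O bond is not touched.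

Step 17
Reactants: 22 protected ester
Product: 23 target, CNP0196085.1
Conditions: aq. HF (48 %), MeCN, 0 °C → rt
Reagents that add atoms: water, O
Why: Aqueous HF cleaves the primary TIPS ether and hydrolyses the methyl ketal through the bridgehead oxocarbenium ion to the thermodynamically preferred bridged hemiketal, whose C4 configuration is fixed by the bridge, while the urocanate ester is stable to acid.

**Compound list**

1 | (R)-(−)-α-phellandrene, (5R)-2-methyl-5-(propan-2-yl)cyclohexa-1,3-diene | CC1=CC[C@H](C(C)C)C=C1 | starting material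
2 | 8,8-dichloro-2-methyl-5-(propan-2-yl)bicyclo[4.2.0]oct-2-en-7-one, cis-fused, four-membered ring anti to isopropyl (C1 bears the carbonyl carbon C2, C10 bears the CCl2 carbon C9) | CC1=CC[C@H](C(C)C)[C@@H](C2=O)[C@H]1C2(Cl)Cl | intermediate
3 | 2-methyl-5-(propan-2-yl)bicyclo[4.2.0]oct-2-en-7-one, configuration as in 2 | CC1=CC[C@H](C(C)C)[C@@H](C2=O)[C@H]1C2 | intermediate
4 | (E)-8-[(dimethylamino)methylidene]-2-methyl-5-(propan-2-yl)bicyclo[4.2.0]oct-2-en-7-one, configuration as in 2 | CC1=CC[C@H](C(C)C)[C@@H](C2=O)[C@H]1/C2=C\N(C)C | intermediate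
5 | methyl 2-(2,2-dimethoxyethyl)-3-methyl-6-(propan-2-yl)cyclohex-3-ene-1-carboxylate, C1 and C10 arms cis, both trans to the C14 isopropyl | CC1=CC[C@H](C(C)C)[C@@H](C(=O)OC)[C@H]1CC(OC)OC | intermediate
6 | 2-(2,2-dimethoxyethyl)-3-methyl-6-(propan-2-yl)cyclohex-3-ene-1-carbaldehyde, configuration as in 5 | CC1=CC[C@H](C(C)C)[C@@H](C=O)[C@H]1CC(OC)OC | intermediate
7 | ethyl (Z)-3-[2-(2,2-dimethoxyethyl)-3-methyl-6-(propan-2-yl)cyclohex-3-en-1-yl]-2-iodoprop-2-enoate, ring configuration as in 5 | CC1=CC[C@H](C(C)C)[C@@H](/C=C(\I)C(=O)OCC)[C@H]1CC(OC)OC | intermediate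
8 | (Z)-3-[2-(2,2-dimethoxyethyl)-3-methyl-6-(propan-2-yl)cyclohex-3-en-1-yl]-2-iodoprop-2-en-1-ol | CC1=CC[C@H](C(C)C)[C@@H](/C=C(\I)CO)[C@H]1CC(OC)OC | intermediate
9 | triisopropylsilyl ether of 8 | CC1=CC[C@H](C(C)C)[C@@H](/C=C(\I)CO[Si](C(C)C)(C(C)C)C(C)C)[C@H]1CC(OC)OC | intermediate
10 | 2-[6-{(Z)-2-iodo-3-[tri(propan-2-yl)silyloxy]prop-1-en-1-yl}-2-methyl-5-(propan-2-yl)cyclohex-2-en-1-yl]acetaldehyde, ring configuration as in 5 | CC1=CC[C@H](C(C)C)[C@@H](/C=C(\I)CO[Si](C(C)C)(C(C)C)C(C)C)[C@H]1CC=O | intermediate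
11 | α-angelica lactone, 5-methylfuran-2(3H)-one | CC1=CCC(=O)O1 | starting material
12 | trimethyl[(5-methylfuran-2-yl)oxy]silane | Cc1ccc(O[Si](C)(C)C)o1 | intermediate
13 | O8-trimethylsilyl ether of 14 | CC1=CC[C@H](C(C)C)[C@@H](/C=C(\I)CO[Si](C(C)C)(C(C)C)C(C)C)[C@H]1C[C@H](O[Si](C)(C)C)[C@@]2(C)OC(=O)C=C2 | intermediate
14 | (5S)-5-[(1S)-1-hydroxy-2-(cyclohexenyl)ethyl]-5-methylfuran-2(5H)-one, cyclohexenyl unit as in 10 (7S,8S in skeleton numbering) | CC1=CC[C@H](C(C)C)[C@@H](/C=C(\I)CO[Si](C(C)C)(C(C)C)C(C)C)[C@H]1C[C@H](O)[C@@]2(C)OC(=O)C=C2 | intermediate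
15 | O8-triethylsilyl ether of 14 | CC1=CC[C@H](C(C)C)[C@@H](/C=C(\I)CO[Si](C(C)C)(C(C)C)C(C)C)[C@H]1C[C@H](O[Si](CC)(CC)CC)[C@@]2(C)OC(=O)C=C2 | intermediate
16 | (Z)-alkenyllithium from 15, lithium in place of iodine at C3 | CC1=CC[C@H](C(C)C)[C@@H](/C=C(\[Li])CO[Si](C(C)C)(C(C)C)C(C)C)[C@H]1C[C@H](O[Si](CC)(CC)CC)[C@@]2(C)OC(=O)C=C2 | intermediate
17 | lithium alkoxide of hemiketal 18 at O4 | CC1=CC[C@H](C(C)C)[C@H]2/C=C(/CO[Si](C(C)C)(C(C)C)C(C)C)[C@@]3(O[Li])C=C[C@](C)(O3)[C@@H](O[Si](CC)(CC)CC)C[C@@H]12 | intermediate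
18 | (1S,4R,7S,8S,10R,14R)-4-hydroxy-4,7-epoxy-8-(triethylsilyloxy)-15-(triisopropylsilyloxy)eunicella-2Z,5Z,11-triene | CC1=CC[C@H](C(C)C)[C@H]2/C=C(/CO[Si](C(C)C)(C(C)C)C(C)C)[C@@]3(O)C=C[C@](C)(O3)[C@@H](O[Si](CC)(CC)CC)C[C@@H]12 | intermediate
19 | (1S,4R,7S,8S,10R,14R)-4-methoxy-4,7-epoxy-15-(triisopropylsilyloxy)eunicella-2Z,5Z,11-trien-8-ol | CC1=CC[C@H](C(C)C)[C@H]2/C=C(/CO[Si](C(C)C)(C(C)C)C(C)C)[C@@]3(OC)C=C[C@](C)(O3)[C@@H](O)C[C@@H]12 | intermediate
20 | 1-methyl-1H-imidazole-4-carbaldehyde | O=Cc1cn(C)cn1 | starting material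
21 | (E)-3-(1-methyl-1H-imidazol-4-yl)prop-2-enoic acid (N-methylurocanic acid) | OC(=O)/C=C/c1cn(C)cn1 | intermediate
22 | 8-O-[(E)-3-(1-methyl-1H-imidazol-4-yl)prop-2-enoyl] ester of 19 | CC1=CC[C@H](C(C)C)[C@H]2/C=C(/CO[Si](C(C)C)(C(C)C)C(C)C)[C@@]3(OC)C=C[C@](C)(O3)[C@@H](OC(=O)/C=C/c4cn(C)cn4)C[C@@H]12 | intermediate
23 | CNP0196085.1, (1S,4R,7S,8S,10R,14R)-4,15-dihydroxy-4,7-epoxyeunicella-2Z,5Z,11-trien-8-yl (E)-3-(1-methyl-1H-imidazol-4-yl)prop-2-enoate | CC1=CC[C@H](C(C)C)[C@H]2/C=C(/CO)[C@@]3(O)C=C[C@](C)(O3)[C@@H](OC(=O)/C=C/c3cn(C)cn3)C[C@@H]12 | target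

**Count and risks**

Total steps: 17 (steps 10 and 15 are one-step side branches). Longest linear sequence: 15 steps (steps 1–9, 11–14, 16, 17).

Most likely to fail:

1. Step 13. The alkenyllithium may be consumed by intermolecular addition, proton transfer or silyl migration before it closes the medium ring, or t-BuLi may attack the lactone before the exchange. The fallback sets out from 15 and returns at 18. The butenolide is reduced with i-Bu2AlH (CH2Cl2, −78 °C) to the lactol F1, which cannot dehydrate to a furan because C7 is quaternary. A Nozaki–Hiyama–Kishi macrocyclisation (CrCl2, NiCl2 cat., DMSO/THF, high dilution), acting on the open (Z)-4-hydroxy-enal tautomer of the lactol, should give the cyclodecadiene diol F2 as a mixture of C4 epimers. Oxidation of its bis-allylic C4 alcohol with MnO2 gives the dienone, which closes with the C7 hydroxyl to hemiketal 18.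

2. Step 11. Facial selectivity on the aldehyde may be poor, or the simple diastereoselection may turn toward the anti series with the methyl-bearing furan. The fallback sets out from 10 and returns at 14, using reagent control that does not depend on the furan. A Z-selective Horner–Wadsworth–Emmons reaction of 10 with (CF3CH2O)2P(O)CH(CH3)CO2Et (KN(SiMe3)2, 18-crown-6, THF, −78 °C) gives the (Z)-2-methyl enoate F3, and i-Bu2AlH reduces it to the (Z)-allylic alcohol F4. Sharpless epoxidation (Ti(OiPr)4, D-(−)-diethyl tartrate, t-BuOOH, 4 Å sieves, CH2Cl2, −20 °C) gives the cis-epoxy alcohol F5; the cyclohexene and the iodoalkene are not allylic alcohols and stay untouched. Dess–Martin oxidation gives the epoxy aldehyde F6, and a Still–Gennari olefination with (CF3CH2O)2P(O)CH2CO2Me gives the (Z)-epoxy enoate F7. With CSA in wet CH2Cl2 the ester carbonyl opens the epoxide at the tertiary carbon C7 with inversion (5-exo), which gives butenolide alcohol 14 with C8 retained.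

3. Step 6. The hindered, strongly stabilised ylide may react slowly, so that the aldehyde epimerises at C1 or the Z/E selectivity erodes. The fallback sets out from 6 and returns at 8. A Corey–Fuchs reaction (CBr4, PPh3, CH2Cl2, 0 °C) gives the dibromoolefin F8; n-BuLi (THF, −78 °C) followed by paraformaldehyde gives the propargylic alcohol F9. Hydroxyl-directed trans-hydrostannation (Bu3SnH, [Cp*RuCl]4 cat., CH2Cl2) places tin on the carbon next to the carbinol and anti to the new hydrogen, which gives the (Z)-alkenylstannane F10. Iododestannylation (I2, CH2Cl2, 0 °C) with retention gives 8.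

**Further compounds**

F1 | step 13 | lactol from 15: 5-hydroxy-2,5-dihydrofuran in place of the butenolide carbonyl, anomeric mixture | CC1=CC[C@H](C(C)C)[C@@H](/C=C(\I)CO[Si](C(C)C)(C(C)C)C(C)C)[C@H]1C[C@H](O[Si](CC)(CC)CC)[C@@]2(C)OC(O)C=C2
F2 | step 13 | (1S,7S,8S,10R,14R)-8-(triethylsilyloxy)-15-(triisopropylsilyloxy)eunicella-2Z,5Z,11-triene-4,7-diol, C4 epimers | CC1=CC[C@H](C(C)C)[C@H]2/C=C(/CO[Si](C(C)C)(C(C)C)C(C)C)C(O)/C=C\[C@](C)(O)[C@@H](O[Si](CC)(CC)CC)C[C@@H]12
F3 | step 11 | ethyl (Z)-2-methyl-4-(cyclohexenyl)but-2-enoate, cyclohexenyl unit as in 10 | CC1=CC[C@H](C(C)C)[C@@H](/C=C(\I)CO[Si](C(C)C)(C(C)C)C(C)C)[C@H]1C/C=C(C)\C(=O)OCC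
F4 | step 11 | (Z)-2-methyl-4-(cyclohexenyl)but-2-en-1-ol | CC1=CC[C@H](C(C)C)[C@@H](/C=C(\I)CO[Si](C(C)C)(C(C)C)C(C)C)[C@H]1C/C=C(C)\CO
F5 | step 11 | cis-2,3-epoxy alcohol from F4 (oxygen delivered by the D-(−)-tartrate catalyst) | CC1=CC[C@H](C(C)C)[C@@H](/C=C(\I)CO[Si](C(C)C)(C(C)C)C(C)C)[C@H]1C[C@@H]2O[C@]2(C)CO
F6 | step 11 | epoxy aldehyde from F5 | CC1=CC[C@H](C(C)C)[C@@H](/C=C(\I)CO[Si](C(C)C)(C(C)C)C(C)C)[C@H]1C[C@@H]2O[C@]2(C)C=O
F7 | step 11 | methyl (Z)-4,5-epoxy-4-methyl-6-(cyclohexenyl)hex-2-enoate from F6 | CC1=CC[C@H](C(C)C)[C@@H](/C=C(\I)CO[Si](C(C)C)(C(C)C)C(C)C)[C@H]1C[C@@H]2O[C@]2(C)/C=C\C(=O)OC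
F8 | step 6 | 1,1-dibromoolefin from 6 | CC1=CC[C@H](C(C)C)[C@@H](C=C(Br)Br)[C@H]1CC(OC)OC
F9 | step 6 | propargylic alcohol, 3-(cyclohexenyl)prop-2-yn-1-ol | CC1=CC[C@H](C(C)C)[C@@H](C#CCO)[C@H]1CC(OC)OC
F10 | step 6 | (Z)-2-(tributylstannyl)allylic alcohol, tin cis to the ring carbon C1 | CC1=CC[C@H](C(C)C)[C@@H](/C=C(\[Sn](CCCC)(CCCC)CCCC)CO)[C@H]1CC(OC)OC
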